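The target does not simply pile up in these flasks: it is made from substrate and partner with the catalyst, and the readings suggest that substrate then attacks it.

| flask | substrate | partner | catalyst | remark | time |
|---|---|---|---|---|---|
| green | 0.050 M | 0.044 M | 25 µM | run made earlier |  |
| teal | 0.050 M | 0.079 M | 25 µM | run made earlier |  |
| red | 0.050 M | 0.13 M | 25 µM | run made earlier |  |
| noon | 0.050 M | 0.0480 M | 25 µM |  | 10 min |
| winter | 0.050 M | 0.0710 M | 25 µM |  | 10 min |
| autumn | 0.050 M | 0.110 M | 25 µM |  | 10 min |

| run | time / min | target / % | substrate / % |
|---|---|---|---|
| green | 0.833 | 16.1 | 81.4 |
| green | 1.50 | 24.1 | 67.8 |
| green | 3.00 | 32.5 | 48.8 |
| green | 5.00 | 37.4 | 32.5 |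
| green | 10.0 | 37.8 | 14.6 |
| teal | 0.833 | 28.0 | 67.8 |
| teal | 1.50 | 39.6 | 49.8 |
| teal | 3.00 | 51.7 | 26.8 |
| teal | 5.00 | 57.0 | 12.8 |
| teal | 10.0 | 60.5 | 2.7 |
| red | 0.833 | 41.8 | 52.8 |
| red | 2.50 | 66.6 | 16.0 |
| red | 5.00 | 74.0 | 2.0 |
| red | 8.00 | 74.6 | 0.2 |
| red | 10.0 | 74.3 | 0 |

(standard deviation of a reading: 0.5 percentage points)

- a species is counted by the substrate in it: one side product counts as two

* which of the two there is more of at the end, counted by the substrate in each, noon (side product / target)
* which of the two there is more of at the end, counted by the substrate in each, winter (side product / target)
* which of the two there is more of at the end, counted by the substrate in each, autumn (side product / target)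
* how much target is there at the end, in percent of the substrate charged: noon
* how much target is there at the end, in percent of the substrate charged: winter
* how much target is there at the end, in percent of the substrate charged: autumn

**Where does the substrate go that is not in target?** In green, the gap between substrate lost and target is 2.50% at 0.833 min and grows to 47.6% at 10.0 min. It starts small while target stands at 16.1%, so I read side product as substrate plus target, holding two substrate and one partner.

**What then tells whether target gains?** On this reading, making and using both consume substrate, so [substrate] cancels when the two rates are compared. Making goes with [partner] and using with [target], so at a fixed catalyst charge their ratio follows [partner]/[target].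

**Can you read the balance point?** In green, target goes from 37.4% to 37.8% between 5.00 min and 10.0 min, flat within the scatter, while substrate falls from 32.5% to 14.6%. Making and using are therefore about equal there. Partner left is the charge minus target minus the side product count divided by two, which is 26.4% of the substrate charged. Dividing by target gives a reading of 0.698. This is the crossing ratio, the [partner]/[target] at which target is made just as fast as it is used up, a selectivity factor for this catalyst charge. Made over used is then [partner]/[target] divided by it.

**That rests on one flat stretch. Does it hold elsewhere?** In teal, between 3.00 min and 5.00 min, substrate lost and target gained give made over used as 2.22. The crossing ratio gives 2.65 at the start of that stretch and 2.16 at its end, so the reading lies between them.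

**And the new flasks?** Target minus side product is −9.8 percentage points in green and 24 points in teal. Noon's partner charge lies near green's, and winter's near teal's, while autumn has more than teal. I therefore expect side product ahead in noon and target ahead in winter and autumn. Straight lines between the runs give 40.4%, 55.3% and 68.9%. I expect these to sit low, since each added partner buys less target in the upper interval than in the lower. Noon, with green's substrate reading, meets the crossing near 44.5% of target, which is my upper figure for noon.

The forecast also sees “side product formed from substrate plus target”, with its own ratio of 0.73 against my 0.698. For the larger share it says side product in noon, target in winter and target in autumn. For target it says 41%, 56% and 70.6%, above my straight lines .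

The flasks give target 41.4% in noon, 57.0% in winter and 71.0% in autumn. The larger share is side product in noon, target in winter and target in autumn. In winter, target is made 4.24 times faster than used at 1.35 min and 1.60 times at 10.0 min. The crossing ratio, applied to winter's end with 45.8% of the partner free, gives made over used as 1.63.

    substrate + partner + catalyst → catalyst + target (k = 4100 L² mol⁻² s⁻¹)
    substrate + target → side product (k = 0.0730 L mol⁻¹ s⁻¹)

Now take winter with 0.030 M of substrate. Even with every substrate turned to target, partner left over target would be 1.37, about twice the crossing ratio, so target should keep gaining. That flask ends with target 72.0%, substrate 2.03% and side product 26.0%.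

The earlier runs and the new flask are calculated for substances that don't exist; noise was put on by code.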